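**Retrosynthetic overview**

1. Target: ent-labda-8(17),13(16),14-trien-19-yl (Z)-p-coumarate. Late disconnections: the (Z)-enoate C=C (Z-selective Horner–Wadsworth–Emmons on a C19 phosphonoacetate), C12–C13 (copper-catalysed Grignard coupling) and C8=C17 (Wittig).
2. Key disconnection C4–C19: formaldehyde adds to a cyclic allylboronate (boron on C2 of ring A) that is generated in the same pot by an intramolecular Diels–Alder reaction of an open-chain trienylboronate. Rings A and B close together in the cycloaddition, then C4–C19 forms with boron-to-carbon chirality relay.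
3. Enabling feature: the quaternary C4 of ring A carries only a methyl and the one-carbon CH2O arm (C19) and is 1,3-related to C2. Ring A (C1–C5, C10) can therefore be the cyclohexene from a C2=C3–C4(CH3)=C5 diene and the C10(CH3)=C1H2 isopropenyl group, while the ring-B carbons C6–C9 are the tether between the ring-fusion atoms C5 and C10.
4. The acyclic precursor comes from a syn-selective catalytic asymmetric allylboration (C8–C9 bond) of a dienylboronate aldehyde with a (Z)-allylboronate. C9 is the only target stereocentre set before the key step, and it steers C5, C10 and C4.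

Key step: step 9

Remark: locants C1–C20 follow labdane numbering (ring A = C1–C5, C10; ring B = C5–C10; C18 = C4 methyl, C19 = C4 CH2O carbon, C20 = C10 methyl); descriptors are CIP. pinB = 4,4,5,5-tetramethyl-1,3,2-dioxaborolan-2-yl, TBS = tert-butyldimethylsilyl, TES = triethylsilyl, Cp = cyclopentadienyl (written σ-bonded in SMILES).

**Route**

Step 1
Reactants: 1 methacrolein
Product: 2 ethyl (2E)-4-methylpenta-2,4-dienoate
Conditions: Ph3P=CHCO2Et, CH2Cl2, rt
Reagents that add atoms: ethyl (triphenylphosphoranylidene)acetate, CCOC(=O)C=P(c1ccccc1)(c1ccccc1)c1ccccc1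
Why: Wittig olefination with a stabilised ylide should give the (E)-enoate.

Step 2
Reactants: 2 ethyl (2E)-4-methylpenta-2,4-dienoate
Product: 3 (2E)-4-methylpenta-2,4-dien-1-ol
Conditions: iBu2AlH (2.2 equiv), CH2Cl2, −78 °C to 0 °C; aqueous work-up
Reagents that add atoms: none
Why: 1,2-reduction of the conjugated ester by the aluminium hydride should leave the diene untouched.

Step 3
Reactants: 3 (2E)-4-methylpenta-2,4-dien-1-ol
Product: 4 tert-butyl(dimethyl){[(2E)-4-methylpenta-2,4-dien-1-yl]oxy}silane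
Conditions: TBSCl, imidazole, DMF, 0 °C to rt
Reagents that add atoms: tert-butyldimethylsilyl chloride, CC(C)(C)[Si](C)(C)Cl
Why: standard silylation of a primary alcohol.

Step 4
Reactants: 4 tert-butyl(dimethyl){[(2E)-4-methylpenta-2,4-dien-1-yl]oxy}silane
Product: 5 tert-butyl(dimethyl){[(3Z)-4-methyl-5-(pinB)pent-3-en-1-yl]oxy}silane
Conditions: pinacolborane (1.1 equiv), Ni(cod)2 (bis(1,5-cyclooctadiene)nickel, 2.5 mol %), PCy3 (2.5 mol %), toluene, rt
Reagents that add atoms: pinacolborane, CC1(C)OBOC1(C)C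
Why: nickel-catalysed 1,4-hydroboration of a 1,3-diene should put hydrogen on the substituted terminus and boron on the CH2 terminus, the s-cis diene complex fixing the (Z)-trisubstituted alkene.

Step 5
Reactants: 6 hex-4-yn-1-ol
Product: 8 (4E)-5-iodohex-4-en-1-ol, via alkenylzirconocene chloride 7 (not isolated)
Conditions: Cp2Zr(H)Cl (2.5 equiv), THF, rt to 45 °C; then I2, 0 °C
Reagents that add atoms: iodine, II
Why: syn-hydrozirconation of the 2-alkyne should, after equilibration with excess hydride, place zirconium on the less hindered methyl-bearing carbon, and iododezirconation proceeds with retention to the (E)-iodide.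

Step 6
Reactants: 8 (4E)-5-iodohex-4-en-1-ol
Product: 9 (4E,6E)-5-methyl-7-(pinB)hepta-4,6-dien-1-ol
Conditions: vinyl-Bpin (2 equiv), Pd(OAc)2 (5 mol %), P(o-tol)3 (10 mol %), AgOAc (1.2 equiv), MeCN, 50 °C
Reagents that add atoms: 4,4,5,5-tetramethyl-2-vinyl-1,3,2-dioxaborolane, C=CB1OC(C)(C)C(C)(C)O1
Why: Mizoroki–Heck coupling of the alkenyl iodide with the vinylboronate under silver acetate conditions should keep boron, retain the iodide geometry and form the new (E)-alkene by β-hydride elimination.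

Step 7
Reactants: 9 (4E,6E)-5-methyl-7-(pinB)hepta-4,6-dien-1-ol
Product: 10 (4E,6E)-5-methyl-7-(pinB)hepta-4,6-dienal
Conditions: Dess–Martin periodinane, CH2Cl2, 0 °C to rt
Reagents that add atoms: none
Why: Dess–Martin oxidation of a primary alcohol is mild enough for the dienylboronate.

Step 8
Reactants: 10 (4E,6E)-5-methyl-7-(pinB)hepta-4,6-dienal; 5 tert-butyl(dimethyl){[(3Z)-4-methyl-5-(pinB)pent-3-en-1-yl]oxy}silane
Product: 12 (3S,4S,7E,9E)-3-[2-(TBSO)ethyl]-2,8-dimethyl-10-(pinB)deca-1,7,9-trien-4-ol, via O-borylated adduct 11 (not isolated)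
Conditions: (R)-3,3'-bis(2,4,6-triisopropylphenyl)-1,1'-binaphthyl-2,2'-diyl hydrogen phosphate (5 mol %), 4 Å molecular sieves, toluene, −30 °C to 0 °C; then H2O
Reagents that add atoms: none
Why: chiral phosphoric acid-catalysed allylboration through a closed chair (Zimmerman–Traxler-type) transition state, in which the (Z)-γ-substituent gives the syn C8/C9 relationship and the catalyst, chosen for attack on the Re face of the aldehyde, should set both centres as (S).

Step 9
Reactants: 12 (3S,4S,7E,9E)-3-[2-(TBSO)ethyl]-2,8-dimethyl-10-(pinB)deca-1,7,9-trien-4-ol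
Product: 15 (4R,5S,8S,9S,10R)-12-(TBSO)-13,14,15,16,17-pentanor-ent-labd-2-ene-8,19-diol, via bicyclic allylboronate 13 (not isolated), via borate ester 14 (not isolated)
Conditions: toluene (0.02 M), BHT (cat.), sealed tube, 190 °C; then (CH2O)n (5 equiv), 90 °C; then H2O
Reagents that add atoms: formaldehyde (from paraformaldehyde), C=O
Why: A thermal intramolecular [4+2] cycloaddition of the (E,E)-1-boryl diene C2=C3–C4=C5 with the tethered isopropenyl group C10=C1 gives the cyclic secondary allylboronate 13, which then adds to formaldehyde through a closed six-membered chair transition state with allylic transposition, forming C4–C19 and moving the alkene to C2=C3. The closest known reaction type is the one-pot Diels–Alder/allylboration sequence of 1-boryl-1,3-dienes (3-methyl dienes give a quaternary centre in the allylboration), combined with the intramolecular Diels–Alder reaction of 1,7,9-decatrienes that carry a methyl on the internal dienophile carbon. Ring A (C1–C5, C10) closes by the [4+2] event itself (bonds C5–C10 and C1–C2), and ring B (C5–C10) closes in the same event as the six-membered ring spanned by the C6–C9 tether. C5 and C10 are set by the chair-like, tether-anti transition state that leads to the trans ring fusion with the C8 hydroxyl and the C9 side chain both equatorial, so the pre-set C9 centre selects the diene face; the transient C2 centre follows from suprafacial addition to the (E,E)-diene (boron cis to the C5–C6 bond), and C4 follows from suprafacial boron-to-carbon relay, so C19 enters cis to boron and hence cis to the C10 methyl. The step needs trans over cis ring fusion and one diene face, which should be secured by the internal methyl of the dienophile (it disfavours the tether-endo array) and by the two equatorial tether substituents, while chemoselectivity is inherent because no other alkene can reach the diene through a six-membered ring.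

Step 10
Reactants: 15 (4R,5S,8S,9S,10R)-12-(TBSO)-13,14,15,16,17-pentanor-ent-labd-2-ene-8,19-diol
Product: 16 (4R,5S,8S,9S,10R)-12-(TBSO)-13,14,15,16,17-pentanor-ent-labdane-8,19-diol
Conditions: H2 (1 atm), Pd/C, EtOAc, rt
Reagents that add atoms: none
Why: heterogeneous catalytic hydrogenation of the only alkene (C2=C3) creates no stereocentre.

Step 11
Reactants: 16 (4R,5S,8S,9S,10R)-12-(TBSO)-13,14,15,16,17-pentanor-ent-labdane-8,19-diol
Product: 17 (4R,5S,9S,10R)-12-(TBSO)-19-hydroxy-13,14,15,16,17-pentanor-ent-labdan-8-one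
Conditions: NaOCl (aq., 1.1 equiv), AcOH, 0 °C to rt
Reagents that add atoms: none
Why: hypochlorite/acetic acid oxidation is selective for secondary over primary alcohols, so the hindered neopentyl C19 hydroxyl should survive, and C9 already has the thermodynamically preferred equatorial side chain.

Step 12
Reactants: 17 (4R,5S,9S,10R)-12-(TBSO)-19-hydroxy-13,14,15,16,17-pentanor-ent-labdan-8-one
Product: 18 (4R,5S,9R,10S)-12-(TBSO)-13,14,15,16-tetranor-ent-labd-8(17)-en-19-ol
Conditions: Ph3PCH3Br (3 equiv), KOtBu (3 equiv), THF, 0 °C to 50 °C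
Reagents that add atoms: methyltriphenylphosphonium bromide (as its ylide), C[P+](c1ccccc1)(c1ccccc1)c1ccccc1.[Br-]
Why: Wittig methylenation of the C8 ketone, with excess ylide covering the free hydroxyl, should install the exocyclic C8=C17 alkene without risk to the equatorial C9 centre.

Step 13
Reactants: 18 (4R,5S,9R,10S)-12-(TBSO)-13,14,15,16-tetranor-ent-labd-8(17)-en-19-ol
Product: 19 (4R,5S,9R,10S)-13,14,15,16-tetranor-ent-labd-8(17)-ene-12,19-diol
Conditions: Bu4NF, THF, rt
Reagents that add atoms: none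
Why: fluoride cleavage of the primary silyl ether.

Step 14
Reactants: 19 (4R,5S,9R,10S)-13,14,15,16-tetranor-ent-labd-8(17)-ene-12,19-diol
Product: 20 (4R,5S,9R,10S)-12-iodo-13,14,15,16-tetranor-ent-labd-8(17)-en-19-ol
Conditions: I2 (1.1 equiv), PPh3 (1.1 equiv), imidazole, CH2Cl2, 0 °C
Reagents that add atoms: iodine, II
Why: Appel-type iodination, in which SN2 displacement should occur at the unhindered C12 carbinol and not at the neopentyl C19 carbinol.

Step 15
Reactants: 20 (4R,5S,9R,10S)-12-iodo-13,14,15,16-tetranor-ent-labd-8(17)-en-19-ol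
Product: 21 (4R,5S,9R,10S)-ent-labda-8(17),13(16),14-trien-19-ol
Conditions: buta-1,3-dien-2-ylmagnesium chloride (3 equiv, from chloroprene and Mg in THF), Li2CuCl4 (5 mol %), THF, −20 °C to rt
Reagents that add atoms: buta-1,3-dien-2-ylmagnesium chloride, C=CC(=C)[Mg]Cl
Why: copper-catalysed cross-coupling of a primary alkyl iodide with an alkenyl Grignard reagent should build the 2-substituted buta-1,3-diene directly, one equivalent of Grignard being consumed by the hydroxyl.

Step 16
Reactants: 21 (4R,5S,9R,10S)-ent-labda-8(17),13(16),14-trien-19-ol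
Product: 22 (4R,5S,9R,10S)-ent-labda-8(17),13(16),14-trien-19-yl bromoacetate
Conditions: BrCH2COBr, pyridine, CH2Cl2, 0 °C
Reagents that add atoms: bromoacetyl bromide, BrCC(Br)=O
Why: acylation of the neopentyl alcohol with a reactive acyl bromide.

Step 17
Reactants: 22 (4R,5S,9R,10S)-ent-labda-8(17),13(16),14-trien-19-yl bromoacetate
Product: 23 (4R,5S,9R,10S)-ent-labda-8(17),13(16),14-trien-19-yl (diphenoxyphosphoryl)acetate
Conditions: (PhO)2P(O)H, Et3N, CH2Cl2, 0 °C to rt
Reagents that add atoms: diphenyl phosphite, O=[PH](Oc1ccccc1)Oc1ccccc1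
Why: Michaelis–Becker alkylation of the phosphite by the α-bromo ester should give the diaryl phosphonoacetate.

Step 18
Reactants: 23 (4R,5S,9R,10S)-ent-labda-8(17),13(16),14-trien-19-yl (diphenoxyphosphoryl)acetate; 24 4-(TBSO)benzaldehyde
Product: 25 (4R,5S,9R,10S)-ent-labda-8(17),13(16),14-trien-19-yl (2Z)-3-[4-(TBSO)phenyl]prop-2-enoate
Conditions: NaH, THF, −78 °C to −20 °C
Reagents that add atoms: none
Why: Horner–Wadsworth–Emmons olefination with a diaryl phosphonoacetate, whose fast irreversible oxaphosphetane collapse should give the (Z)-enoate with an aromatic aldehyde.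

Step 19
Reactants: 25 (4R,5S,9R,10S)-ent-labda-8(17),13(16),14-trien-19-yl (2Z)-3-[4-(TBSO)phenyl]prop-2-enoate
Product: 26 (4R,5S,9R,10S)-ent-labda-8(17),13(16),14-trien-19-yl (2Z)-3-(4-hydroxyphenyl)prop-2-enoate
Conditions: Bu4NF, AcOH, THF, 0 °C, in the dark
Reagents that add atoms: none
Why: buffered fluoride cleavage of the aryl silyl ether should leave the ester and the (Z)-alkene untouched.

**Compound list**

1 | methacrolein (2-methylprop-2-enal) | CC(=C)C=O | starting material
2 | ethyl (2E)-4-methylpenta-2,4-dienoate | CCOC(=O)/C=C/C(C)=C | intermediate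
3 | (2E)-4-methylpenta-2,4-dien-1-ol | OC/C=C/C(C)=C | intermediate
4 | tert-butyl(dimethyl){[(2E)-4-methylpenta-2,4-dien-1-yl]oxy}silane | CC(C)(C)[Si](C)(C)OC/C=C/C(C)=C | intermediate
5 | tert-butyl(dimethyl){[(3Z)-4-methyl-5-(pinB)pent-3-en-1-yl]oxy}silane | CC(C)(C)[Si](C)(C)OCC/C=C(C)\CB1OC(C)(C)C(C)(C)O1 | intermediate
6 | hex-4-yn-1-ol | CC#CCCCO | starting material
7 | (E)-alkenylzirconocene chloride: Cp2Zr(Cl) on C5 of hex-4-en-1-ol (cis to H4) and Cp2Zr(Cl) on oxygen | C/C(=C\CCCO[Zr](Cl)(C1C=CC=C1)C1C=CC=C1)[Zr](Cl)(C1C=CC=C1)C1C=CC=C1 | intermediate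
8 | (4E)-5-iodohex-4-en-1-ol | C/C(I)=C\CCCO | intermediate
9 | (4E,6E)-5-methyl-7-(pinB)hepta-4,6-dien-1-ol | OCCC/C=C(C)/C=C/B1OC(C)(C)C(C)(C)O1 | intermediate
10 | (4E,6E)-5-methyl-7-(pinB)hepta-4,6-dienal | O=CCC/C=C(C)/C=C/B1OC(C)(C)C(C)(C)O1 | intermediate
11 | O-pinB ether of 12: 2-{[(3S,4S,7E,9E)-3-[2-(TBSO)ethyl]-2,8-dimethyl-10-(pinB)deca-1,7,9-trien-4-yl]oxy}-4,4,5,5-tetramethyl-1,3,2-dioxaborolane | CC(C)(C)[Si](C)(C)OCC[C@@H](C(C)=C)[C@@H](OB1OC(C)(C)C(C)(C)O1)CC/C=C(C)/C=C/B2OC(C)(C)C(C)(C)O2 | intermediate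
12 | (3S,4S,7E,9E)-3-[2-(TBSO)ethyl]-2,8-dimethyl-10-(pinB)deca-1,7,9-trien-4-ol | CC(C)(C)[Si](C)(C)OCC[C@@H](C(C)=C)[C@@H](O)CC/C=C(C)/C=C/B1OC(C)(C)C(C)(C)O1 | intermediate
13 | (2R,5R,8S,9S,10R)-12-(TBSO)-2-(pinB)-13,14,15,16,17,19-hexanor-ent-labd-3-en-8-ol (trans-fused; boron on C2 cis to the C10 methyl) | CC(C)(C)[Si](C)(C)OCC[C@@H]1[C@@H](O)CC[C@@H]2C(C)=C[C@H](B3OC(C)(C)C(C)(C)O3)C[C@@]12C | intermediate
14 | (4R,5S,8S,9S,10R)-12-(TBSO)-19-(pinB-oxy)-13,14,15,16,17-pentanor-ent-labd-2-en-8-ol | CC(C)(C)[Si](C)(C)OCC[C@@H]1[C@@H](O)CC[C@@H]2[C@](C)(COB3OC(C)(C)C(C)(C)O3)C=CC[C@@]12C | intermediate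
15 | (4R,5S,8S,9S,10R)-12-(TBSO)-13,14,15,16,17-pentanor-ent-labd-2-ene-8,19-diol (C19 axial, cis to the C10 methyl; C8 OH and C9 chain equatorial) | CC(C)(C)[Si](C)(C)OCC[C@@H]1[C@@H](O)CC[C@@H]2[C@](C)(CO)C=CC[C@@]12C | intermediate
16 | (4R,5S,8S,9S,10R)-12-(TBSO)-13,14,15,16,17-pentanor-ent-labdane-8,19-diol | CC(C)(C)[Si](C)(C)OCC[C@@H]1[C@@H](O)CC[C@@H]2[C@](C)(CO)CCC[C@@]12C | intermediate
17 | (4R,5S,9S,10R)-12-(TBSO)-19-hydroxy-13,14,15,16,17-pentanor-ent-labdan-8-one | CC(C)(C)[Si](C)(C)OCC[C@@H]1C(=O)CC[C@@H]2[C@](C)(CO)CCC[C@@]12C | intermediate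
18 | (4R,5S,9R,10S)-12-(TBSO)-13,14,15,16-tetranor-ent-labd-8(17)-en-19-ol | CC(C)(C)[Si](C)(C)OCC[C@@H]1C(=C)CC[C@@H]2[C@](C)(CO)CCC[C@@]12C | intermediate
19 | (4R,5S,9R,10S)-13,14,15,16-tetranor-ent-labd-8(17)-ene-12,19-diol | OCC[C@@H]1C(=C)CC[C@@H]2[C@](C)(CO)CCC[C@@]12C | intermediate
20 | (4R,5S,9R,10S)-12-iodo-13,14,15,16-tetranor-ent-labd-8(17)-en-19-ol | ICC[C@@H]1C(=C)CC[C@@H]2[C@](C)(CO)CCC[C@@]12C | intermediate
21 | (4R,5S,9R,10S)-ent-labda-8(17),13(16),14-trien-19-ol | C=CC(=C)CC[C@@H]1C(=C)CC[C@@H]2[C@](C)(CO)CCC[C@@]12C | intermediate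
22 | (4R,5S,9R,10S)-ent-labda-8(17),13(16),14-trien-19-yl bromoacetate | C=CC(=C)CC[C@@H]1C(=C)CC[C@@H]2[C@](C)(COC(=O)CBr)CCC[C@@]12C | intermediate
23 | (4R,5S,9R,10S)-ent-labda-8(17),13(16),14-trien-19-yl (diphenoxyphosphoryl)acetate | C=CC(=C)CC[C@@H]1C(=C)CC[C@@H]2[C@](C)(COC(=O)CP(=O)(Oc3ccccc3)Oc3ccccc3)CCC[C@@]12C | intermediate
24 | 4-[(tert-butyldimethylsilyl)oxy]benzaldehyde | O=Cc1ccc(O[Si](C)(C)C(C)(C)C)cc1 | starting material
25 | (4R,5S,9R,10S)-ent-labda-8(17),13(16),14-trien-19-yl (2Z)-3-[4-(TBSO)phenyl]prop-2-enoate | C=CC(=C)CC[C@@H]1C(=C)CC[C@@H]2[C@](C)(COC(=O)/C=C\c3ccc(O[Si](C)(C)C(C)(C)C)cc3)CCC[C@@]12C | intermediate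
26 | (4R,5S,9R,10S)-ent-labda-8(17),13(16),14-trien-19-yl (2Z)-3-(4-hydroxyphenyl)prop-2-enoate | C=CC(=C)CC[C@@H]1C(=C)CC[C@@H]2[C@](C)(COC(=O)/C=C\c3ccc(O)cc3)CCC[C@@]12C | target

**Step count and risks**

Total step count: 19. Longest linear sequence: 16 steps (steps 1–4, then 8–19); the second branch (steps 5–7) joins at step 8.

Steps most likely to fail:

1. Step 9. The cycloaddition of the unactivated isopropenyl group needs prolonged heating. During it the allylboron unit may be lost by protonolysis through the free C8 hydroxyl or by 1,3-boryl migration, and the transfer of formaldehyde to C4 beneath the axial C10 methyl may be too slow to compete. The fallback keeps the cycloaddition but makes C4–C19 by a [2,3]-sigmatropic shift instead of allylboration; it sets out from 12 and returns at 15. Compound 12 would be silylated (Et3SiCl, imidazole) to its C8 triethylsilyl ether F1. Thermolysis (toluene, 190 °C) would give the isolated cycloadduct, the bicyclic allylboronate F2. Oxidation with NaBO3 (retention at C2) would give the allylic alcohol F3. O-Alkylation (KH, ICH2SnBu3) would give the stannylmethyl ether F4. Tin–lithium exchange (n-BuLi, THF, −78 °C) would trigger the [2,3]-Wittig–Still rearrangement, suprafacial from the pseudo-axial C2 oxygen to C4, to give the homoallylic alcohol F5. Pyridinium p-toluenesulfonate in MeOH at 0 °C would remove the triethylsilyl group to give 15.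

2. Step 8. Enantio-induction may be insufficient, or turnover low, when the hindered β-methylated (Z)-boronate meets an aliphatic aldehyde; this would erode the absolute control that C9 must pass on to the key step. The fallback replaces catalyst control by resolution; it sets out from 5 and 10 and returns at 12. Uncatalysed allylboration (toluene, 40 °C) keeps the syn selectivity of the closed transition state. It would give borate 11 together with its enantiomer, the (3R,4R) O-borylated adduct F6, and after hydrolysis alcohol 12 together with its enantiomer, the (3R,4R) alcohol F7. Lipase-catalysed acylation (immobilised Candida antarctica lipase B, vinyl acetate, hexane) should, by the empirical size rule for secondary alcohols, acetylate the (4R) carbinol to the (3R,4R) acetate F8. Compound 12 would be left behind and separated by chromatography.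

3. Step 11. The primary C19 hydroxyl may be oxidised in competition with the secondary C8 hydroxyl, or the silyl ether may be lost in the acidic medium. The fallback uses protection instead of chemoselective oxidation; it sets out from 16 and returns at 19. Selective silylation of the primary hydroxyl (TBSCl, imidazole, CH2Cl2, 0 °C) would give the 12,19-bis-silyl ether alcohol F9. Dess–Martin oxidation would give the bis-silyl ketone F10. Wittig methylenation (Ph3PCH3Br, KOtBu) would give the bis-silyl exocyclic alkene F11. Bu4NF would remove both silyl groups to give 19.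

Further compounds
F1 | step 9 | (3S,4S,7E,9E)-3-[2-(TBSO)ethyl]-2,8-dimethyl-10-(pinB)-4-(TESO)deca-1,7,9-triene | CC(C)(C)[Si](C)(C)OCC[C@@H](C(C)=C)[C@@H](O[Si](CC)(CC)CC)CC/C=C(C)/C=C/B1OC(C)(C)C(C)(C)O1
F2 | step 9 | (2R,5R,8S,9S,10R)-12-(TBSO)-8-(TESO)-2-(pinB)-13,14,15,16,17,19-hexanor-ent-labd-3-ene | CC(C)(C)[Si](C)(C)OCC[C@@H]1[C@@H](O[Si](CC)(CC)CC)CC[C@@H]2C(C)=C[C@H](B3OC(C)(C)C(C)(C)O3)C[C@@]12C
F3 | step 9 | (2R,5R,8S,9S,10R)-12-(TBSO)-8-(TESO)-13,14,15,16,17,19-hexanor-ent-labd-3-en-2-ol | CC(C)(C)[Si](C)(C)OCC[C@@H]1[C@@H](O[Si](CC)(CC)CC)CC[C@@H]2C(C)=C[C@H](O)C[C@@]12C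
F4 | step 9 | (2R,5R,8S,9S,10R)-12-(TBSO)-8-(TESO)-2-[(tributylstannyl)methoxy]-13,14,15,16,17,19-hexanor-ent-labd-3-ene | CC(C)(C)[Si](C)(C)OCC[C@@H]1[C@@H](O[Si](CC)(CC)CC)CC[C@@H]2C(C)=C[C@H](OC[Sn](CCCC)(CCCC)CCCC)C[C@@]12C
F5 | step 9 | (4R,5S,8S,9S,10R)-12-(TBSO)-8-(TESO)-13,14,15,16,17-pentanor-ent-labd-2-en-19-ol | CC(C)(C)[Si](C)(C)OCC[C@@H]1[C@@H](O[Si](CC)(CC)CC)CC[C@@H]2[C@](C)(CO)C=CC[C@@]12C
F6 | step 8 | 2-{[(3R,4R,7E,9E)-3-[2-(TBSO)ethyl]-2,8-dimethyl-10-(pinB)deca-1,7,9-trien-4-yl]oxy}-4,4,5,5-tetramethyl-1,3,2-dioxaborolane | CC(C)(C)[Si](C)(C)OCC[C@H](C(C)=C)[C@H](OB1OC(C)(C)C(C)(C)O1)CC/C=C(C)/C=C/B2OC(C)(C)C(C)(C)O2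
F7 | step 8 | (3R,4R,7E,9E)-3-[2-(TBSO)ethyl]-2,8-dimethyl-10-(pinB)deca-1,7,9-trien-4-ol | CC(C)(C)[Si](C)(C)OCC[C@H](C(C)=C)[C@H](O)CC/C=C(C)/C=C/B1OC(C)(C)C(C)(C)O1
F8 | step 8 | (3R,4R,7E,9E)-3-[2-(TBSO)ethyl]-2,8-dimethyl-10-(pinB)deca-1,7,9-trien-4-yl acetate | CC(C)(C)[Si](C)(C)OCC[C@H](C(C)=C)[C@H](OC(C)=O)CC/C=C(C)/C=C/B1OC(C)(C)C(C)(C)O1
F9 | step 11 | (4R,5S,8S,9S,10R)-12,19-bis(TBSO)-13,14,15,16,17-pentanor-ent-labdan-8-ol | CC(C)(C)[Si](C)(C)OCC[C@@H]1[C@@H](O)CC[C@@H]2[C@](C)(CO[Si](C)(C)C(C)(C)C)CCC[C@@]12C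
F10 | step 11 | (4R,5S,9S,10R)-12,19-bis(TBSO)-13,14,15,16,17-pentanor-ent-labdan-8-one | CC(C)(C)[Si](C)(C)OCC[C@@H]1C(=O)CC[C@@H]2[C@](C)(CO[Si](C)(C)C(C)(C)C)CCC[C@@]12C
F11 | step 11 | (4R,5S,9R,10S)-12,19-bis(TBSO)-13,14,15,16-tetranor-ent-labd-8(17)-ene | CC(C)(C)[Si](C)(C)OCC[C@@H]1C(=C)CC[C@@H]2[C@](C)(CO[Si](C)(C)C(C)(C)C)CCC[C@@]12C
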